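A direct plan would join three ready-made rings by phenoxide addition–elimination on a halogenated quinone.
The ring A phenol would displace chloride from 3-chloro-2-methyl-5-(propan-2-yl)cyclohexa-2,5-diene-1,4-dione A1 to give the aryloxyquinone A2.
A2 would be reduced and mono-O-methylated to the ring A–ring B phenol A3, and A3 would attack A1 once more.
Its weakest points would be:
(a) the building of A1 itself, about seven steps from open-chain material for a small quinone that adds little complexity;
(b) the mono-methylation of the ring B hydroquinone, which would need a silyl/benzyl relay of some six steps whose first, purely steric, choice between two OH groups is left to chance;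
(c) the last etherification, where a phenoxide flanked by isopropyl and aryloxy groups would have to attack a base-sensitive quinone on the most advanced material.

**Plan of the new route**
Ring A is the terminal methoxyarene, ring C the quinone, ring B the central benzene (C-1 O to ring C, C-2 O to ring A, C-3 CH3, C-4 OCH3, C-5 H, C-6 isopropyl).
Retrosynthesis: the quinone is traced to a thymol-type phenol, the O–CH3 bond at C-4 of ring B is cut, and ring B itself is cut at C-3/C-4, C-4/C-5 and C-1/C-2 into an aryloxy(vinyl)ketene carrying ring C and an aryl prop-1-ynyl ether carrying ring A.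
Rings A and C therefore come first, both from thymol, and ring B arises last, between them, from trichloroethylene, iodomethane, trichloroacetate, formaldehyde and 3-methylbutanal.
The enabling feature is the 1,2,4-trioxygenation of ring B, with the C-4 oxygen meta to ether carbon C-2 and para to ether carbon C-1, CH3 on C-3 and the only ring hydrogen on C-5. A vinylketene/ynol ether benzannulation writes exactly this pattern (ketene carbon = C-4, alkyne carbons = C-3 and C-2, ketene alpha carbon = C-1, vinyl carbons = C-6 and C-5).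
No quinone is built from open-chain material, ring B is born with a single free OH (the one to be methylated), and the crowded B–O–C oxygen is attached early to an sp3 carbon by a Jocic reaction instead of late to a quinone.

Key step: step 11

Assumption: compounds 13 to 17 and 19 are racemic; their single stereocentre is erased in step 11 and the target is achiral. Ynol ether 6 is taken to survive chromatography on base-washed silica and storage at −20 °C.

**Step 1**
Reactants: 1 thymol (5-methyl-2-(propan-2-yl)phenol)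
Product: 2 4-bromo-5-methyl-2-(propan-2-yl)phenol
Conditions: NBS (1.0 equiv), MeCN, 0 °C → rt
Reagents that add atoms: N-bromosuccinimide, O=C1CCC(=O)N1Br
Why: Electrophilic aromatic bromination enters only at the position para to OH, the most activated and least hindered site.

**Step 2**
Reactants: 2 4-bromo-5-methyl-2-(propan-2-yl)phenol
Product: 3 4-methoxy-5-methyl-2-(propan-2-yl)phenol
Conditions: NaOMe (5 equiv, 25% in MeOH), CuI (0.2 equiv), DMF, 110 °C
Reagents that add atoms: sodium methoxide, C[O-].[Na+]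
Why: Copper-catalysed Ullmann-type methoxylation replaces Br by OCH3 at the same carbon, and the free phenoxide is tolerated because methoxide is no methylating agent.

**Step 3**
Reactants: 3 4-methoxy-5-methyl-2-(propan-2-yl)phenol
Product: 4 1-{[(E)-1,2-dichloroethenyl]oxy}-4-methoxy-5-methyl-2-(propan-2-yl)benzene
Conditions: trichloroethylene (1.5 equiv), K2CO3 (2 equiv), DMF, 70 °C
Reagents that add atoms: trichloroethylene, ClC=C(Cl)Cl
Why: Base turns trichloroethylene into dichloroacetylene, to which the phenoxide adds anti (the established elimination–addition route to aryl 1,2-dichlorovinyl ethers), placing on oxygen the two carbons that become C-2 and C-3 of ring B.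

**Step 4**
Reactants: 4 1-{[(E)-1,2-dichloroethenyl]oxy}-4-methoxy-5-methyl-2-(propan-2-yl)benzene
Product: 6 1-methoxy-2-methyl-5-(propan-2-yl)-4-(prop-1-yn-1-yloxy)benzene, via lithium acetylide 5 (not isolated)
Conditions: n-BuLi (2.3 equiv), THF, −78 → −40 °C; MeI (3 equiv), DMPU, −78 °C → rt; base-washed silica
Reagents that add atoms: iodomethane, CI; n-butyllithium, [Li]CCCC (lithium of 5 only)
Why: Dehydrochlorination to the chloroalkynyl ether and chlorine–lithium exchange give acetylide 5, which MeI methylates on carbon (the established alkynyl ether synthesis from dichlorovinyl ethers).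

**Step 5**
Reactants: 1 thymol (5-methyl-2-(propan-2-yl)phenol)
Product: 7 2-hydroxy-6-methyl-3-(propan-2-yl)benzaldehyde
Conditions: MgCl2 (1.5 equiv), Et3N (3.75 equiv), (CH2O)n (6.75 equiv), MeCN, reflux; then 1 M HCl
Reagents that add atoms: formaldehyde (as paraformaldehyde), C=O
Why: The magnesium-phenoxide-directed ortho-formylation (Casnati–Skattebøl) can only occur at the single free ortho position, between OH and the ring methyl.

**Step 6**
Reactants: 7 2-hydroxy-6-methyl-3-(propan-2-yl)benzaldehyde
Product: 8 2-(benzyloxy)-6-methyl-3-(propan-2-yl)benzaldehyde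
Conditions: BnBr (1.2 equiv), K2CO3 (2 equiv), DMF, 60 °C
Reagents that add atoms: benzyl bromide, BrCc1ccccc1
Why: A Williamson ether synthesis masks the oxygen that will end as the quinone oxygen next to the isopropyl group of ring C, and the benzyl ether survives every step up to hydrogenolysis.

**Step 7**
Reactants: 8 2-(benzyloxy)-6-methyl-3-(propan-2-yl)benzaldehyde
Product: 10 2-(benzyloxy)-6-methyl-3-(propan-2-yl)phenol, via aryl formate 9 (not isolated)
Conditions: mCPBA (1.5 equiv), CH2Cl2, 0 °C → rt; then K2CO3 (0.2 equiv), MeOH, rt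
Reagents that add atoms: 3-chloroperoxybenzoic acid, OOC(=O)c1cccc(Cl)c1
Why: In this Baeyer–Villiger (Dakin-type) oxidation the electron-rich aryl group migrates in preference to H, and methanolysis of formate 9 frees the phenol whose oxygen becomes the B–O–C ether oxygen.

**Step 8**
Reactants: 11 3-methylbutanal
Product: 12 3-methyl-2-methylidenebutanal
Conditions: 37% aq. CH2O (1.1 equiv), pyrrolidine (10 mol%), propanoic acid (10 mol%), i-PrOH, 45 °C; distillation
Reagents that add atoms: formaldehyde, C=O
Why: Amine-catalysed Mannich condensation–elimination (alpha-methylenation of an aldehyde) installs the CH2 that becomes C-5, the only C–H carbon of ring B.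

**Step 9**
Reactants: 12 3-methyl-2-methylidenebutanal
Product: 13 1,1,1-trichloro-4-methyl-3-methylidenepentan-2-ol (racemic)
Conditions: CCl3CO2Na (1.5 equiv), CCl3CO2H (1.5 equiv), DMF, 0 °C → rt
Reagents that add atoms: sodium trichloroacetate, [Na+].[O-]C(=O)C(Cl)(Cl)Cl
Why: Decarboxylation of trichloroacetate gives the trichloromethyl anion, which adds 1,2 to the enal (Corey–Link-type carbinol synthesis); the new stereocentre is racemic and is erased in step 11.

**Step 10**
Reactants: 13 1,1,1-trichloro-4-methyl-3-methylidenepentan-2-ol; 10 2-(benzyloxy)-6-methyl-3-(propan-2-yl)phenol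
Product: 16 2-[2-(benzyloxy)-6-methyl-3-(propan-2-yl)phenoxy]-4-methyl-3-methylidenepentanoic acid (racemic), via dichloroepoxide 14 (not isolated), via acyl chloride 15 (not isolated)
Conditions: 13 (1.5 equiv), NaOH (5 equiv), DME/H2O, 0 °C → rt; then 1 M HCl
Reagents that add atoms: sodium hydroxide, [Na+].[OH-] (hydroxyl oxygen of the carboxyl group)
Why: In this Jocic reaction the alkoxide of 13 closes to gem-dichloroepoxide 14, the phenoxide opens it by SN2 attack at the allylic carbon and the acyl chloride 15 so formed is hydrolysed, so the crowded ether oxygen is bonded to an sp3 carbon before ring B exists.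

**Step 11**
Reactants: 16 2-[2-(benzyloxy)-6-methyl-3-(propan-2-yl)phenoxy]-4-methyl-3-methylidenepentanoic acid; 6 1-methoxy-2-methyl-5-(propan-2-yl)-4-(prop-1-yn-1-yloxy)benzene
Product: 22 4-[2-(benzyloxy)-6-methyl-3-(propan-2-yl)phenoxy]-3-[4-methoxy-5-methyl-2-(propan-2-yl)phenoxy]-2-methyl-5-(propan-2-yl)phenol, via acyloxypyridinium salt 17 (not isolated), via vinylketene 18 (not isolated), via cyclobutenone 19 (not isolated), via dienylketene 20 (not isolated), via cyclohexadienone 21 (not isolated)
Conditions: 16 (1.3 equiv), 2-chloro-1-methylpyridinium iodide (1.5 equiv), Et3N (1.3 equiv), CH2Cl2, rt, 1 h; this solution of 17 added over 4 h to 6 (1.0 equiv), Et3N (3 equiv), toluene, 40 °C; CH2Cl2 distilled off, then 110 °C, 6 h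
Reagents that add atoms: 2-chloro-1-methylpyridinium iodide, C[n+]1ccccc1Cl.[I-] (1-methylpyridinium unit and iodide of 17 only)
Why: Proposed new method: the carboxylate of 16 displaces chloride from 2-chloro-1-methylpyridinium iodide to give acyloxypyridinium salt 17, from which Et3N removes the alpha proton (activated by O, C=O and the alkene) with loss of 1-methylpyridin-2-one to give aryloxy(vinyl)ketene 18, whose carbonyl carbon is attacked by the nucleophilic CH3-bearing carbon of ynol ether 6, and collapse of the zwitterion closes cyclobutenone 19 by a polar [2+2] cycloaddition. At 110 °C 19 opens in a 4-pi electrocyclic reaction to the (3Z)-dienylketene 20, which closes ring B by a thermal disrotatory 6-pi electrocyclisation between the ketene carbon and the terminal CH2 and tautomerises from dienone 21 to phenol 22. The closest known reaction types are the Danheiser benzannulation (vinylketene from a cyclobutenone plus an alkoxyalkyne), the Moore ring expansion of 4-oxy-4-vinylcyclobutenones and the generation of alkoxyketenes from alpha-alkoxy acids with 2-chloro-1-methylpyridinium salts; new are the alpha-aryloxy vinylketene and the aryl ynol ether as partner. No stereocentre survives: the centre of 16 is lost in 18, and the quaternary carbon of racemic 19 becomes sp2 on ring opening. The step needs regioselectivity in the [2+2] event, which the polarisation of the ynol ether secures (its oxygen-bearing carbon can only bond to the ketene alpha carbon), and inward rotation of the vinyl group on ring opening, which the aryloxy donor on the same carbon secures by its preference for outward rotation, a wrong rotation being reversible. Slow addition keeps the ketene dilute against dimerisation, and the activation under basic conditions, with the acid fully converted to 17 before it meets 6, protects the acid-sensitive ynol ether.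

**Step 12**
Reactants: 22 4-[2-(benzyloxy)-6-methyl-3-(propan-2-yl)phenoxy]-3-[4-methoxy-5-methyl-2-(propan-2-yl)phenoxy]-2-methyl-5-(propan-2-yl)phenol
Product: 23 2-(benzyloxy)-3-{4-methoxy-2-[4-methoxy-5-methyl-2-(propan-2-yl)phenoxy]-3-methyl-6-(propan-2-yl)phenoxy}-4-methyl-1-(propan-2-yl)benzene
Conditions: MeI (2 equiv), K2CO3 (2 equiv), acetone, reflux
Reagents that add atoms: iodomethane, CI
Why: Williamson methylation of the only free phenol, flanked by CH3 and H, gives the ring B methoxy group without any selectivity question.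

**Step 13**
Reactants: 23 2-(benzyloxy)-3-{4-methoxy-2-[4-methoxy-5-methyl-2-(propan-2-yl)phenoxy]-3-methyl-6-(propan-2-yl)phenoxy}-4-methyl-1-(propan-2-yl)benzene
Product: 24 2-{4-methoxy-2-[4-methoxy-5-methyl-2-(propan-2-yl)phenoxy]-3-methyl-6-(propan-2-yl)phenoxy}-3-methyl-6-(propan-2-yl)phenol
Conditions: H2 (1 atm), 10% Pd/C, EtOAc, rt
Reagents that add atoms: none
Why: Catalytic hydrogenolysis cleaves only the benzylic C–O bond, while diaryl ethers and methyl ethers are inert.

**Step 14**
Reactants: 24 2-{4-methoxy-2-[4-methoxy-5-methyl-2-(propan-2-yl)phenoxy]-3-methyl-6-(propan-2-yl)phenoxy}-3-methyl-6-(propan-2-yl)phenol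
Product: 25 3-{4-methoxy-2-[4-methoxy-5-methyl-2-(propan-2-yl)phenoxy]-3-methyl-6-(propan-2-yl)phenoxy}-2-methyl-5-(propan-2-yl)cyclohexa-2,5-diene-1,4-dione (target; achiral)
Conditions: Co(salen) [Co(C16H14N2O2), divalent cobalt] (15 mol%), O2 (1 atm), DMF, rt
Reagents that add atoms: dioxygen, O=O
Why: Cobalt–salen-catalysed aerobic oxidation of a phenol with a free para position (the reaction type that turns thymol into thymoquinone) should give the para-quinone, since rings A and B carry no free OH and both ortho positions of the phenol are blocked.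

**Compound list**
1 | thymol, 5-methyl-2-(propan-2-yl)phenol | Cc1ccc(C(C)C)c(O)c1 | starting material
2 | 4-bromo-5-methyl-2-(propan-2-yl)phenol | Cc1cc(O)c(C(C)C)cc1Br | intermediate
3 | 4-methoxy-5-methyl-2-(propan-2-yl)phenol | COc1cc(C(C)C)c(O)cc1C | intermediate
4 | 1-{[(E)-1,2-dichloroethenyl]oxy}-4-methoxy-5-methyl-2-(propan-2-yl)benzene | COc1cc(C(C)C)c(O/C(Cl)=C\Cl)cc1C | intermediate
5 | lithium [4-methoxy-5-methyl-2-(propan-2-yl)phenoxy]ethynide | [Li]C#COc1cc(C)c(OC)cc1C(C)C | intermediate (not isolated)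
6 | 1-methoxy-2-methyl-5-(propan-2-yl)-4-(prop-1-yn-1-yloxy)benzene | CC#COc1cc(C)c(OC)cc1C(C)C | intermediate
7 | 2-hydroxy-6-methyl-3-(propan-2-yl)benzaldehyde | Cc1ccc(C(C)C)c(O)c1C=O | intermediate
8 | 2-(benzyloxy)-6-methyl-3-(propan-2-yl)benzaldehyde | Cc1ccc(C(C)C)c(OCc2ccccc2)c1C=O | intermediate
9 | 2-(benzyloxy)-6-methyl-3-(propan-2-yl)phenyl formate | Cc1ccc(C(C)C)c(OCc2ccccc2)c1OC=O | intermediate (not isolated)
10 | 2-(benzyloxy)-6-methyl-3-(propan-2-yl)phenol | Cc1ccc(C(C)C)c(OCc2ccccc2)c1O | intermediate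
11 | 3-methylbutanal | CC(C)CC=O | starting material
12 | 3-methyl-2-methylidenebutanal | CC(C)C(=C)C=O | intermediate
13 | 1,1,1-trichloro-4-methyl-3-methylidenepentan-2-ol (racemic) | CC(C)C(=C)C(O)C(Cl)(Cl)Cl | intermediate
14 | 2,2-dichloro-3-(3-methylbut-1-en-2-yl)oxirane (racemic) | CC(C)C(=C)C1OC1(Cl)Cl | intermediate (not isolated)
15 | 2-[2-(benzyloxy)-6-methyl-3-(propan-2-yl)phenoxy]-4-methyl-3-methylidenepentanoyl chloride (racemic) | CC(C)C(=C)C(Oc1c(C)ccc(C(C)C)c1OCc1ccccc1)C(Cl)=O | intermediate (not isolated)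
16 | 2-[2-(benzyloxy)-6-methyl-3-(propan-2-yl)phenoxy]-4-methyl-3-methylidenepentanoic acid (racemic) | CC(C)C(=C)C(Oc1c(C)ccc(C(C)C)c1OCc1ccccc1)C(O)=O | intermediate
17 | 2-({2-[2-(benzyloxy)-6-methyl-3-(propan-2-yl)phenoxy]-4-methyl-3-methylidenepentanoyl}oxy)-1-methylpyridin-1-ium iodide (racemic) | CC(C)C(=C)C(Oc1c(C)ccc(C(C)C)c1OCc1ccccc1)C(=O)Oc1cccc[n+]1C.[I-] | intermediate (not isolated)
18 | 2-[2-(benzyloxy)-6-methyl-3-(propan-2-yl)phenoxy]-4-methyl-3-methylidenepent-1-en-1-one | CC(C)C(=C)C(Oc1c(C)ccc(C(C)C)c1OCc1ccccc1)=C=O | intermediate (not isolated)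
19 | 4-[2-(benzyloxy)-6-methyl-3-(propan-2-yl)phenoxy]-3-[4-methoxy-5-methyl-2-(propan-2-yl)phenoxy]-2-methyl-4-(3-methylbut-1-en-2-yl)cyclobut-2-en-1-one (racemic) | CC1=C(Oc2cc(C)c(OC)cc2C(C)C)C(Oc2c(C)ccc(C(C)C)c2OCc2ccccc2)(C(=C)C(C)C)C1=O | intermediate (not isolated)
20 | (3Z)-4-[2-(benzyloxy)-6-methyl-3-(propan-2-yl)phenoxy]-3-[4-methoxy-5-methyl-2-(propan-2-yl)phenoxy]-2,6-dimethyl-5-methylidenehepta-1,3-dien-1-one | CC(=C=O)/C(Oc1cc(C)c(OC)cc1C(C)C)=C(Oc1c(C)ccc(C(C)C)c1OCc1ccccc1)\C(=C)C(C)C | intermediate (not isolated)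
21 | 4-[2-(benzyloxy)-6-methyl-3-(propan-2-yl)phenoxy]-3-[4-methoxy-5-methyl-2-(propan-2-yl)phenoxy]-2-methyl-5-(propan-2-yl)cyclohexa-2,4-dien-1-one | CC1=C(Oc2cc(C)c(OC)cc2C(C)C)C(Oc2c(C)ccc(C(C)C)c2OCc2ccccc2)=C(C(C)C)CC1=O | intermediate (not isolated)
22 | 4-[2-(benzyloxy)-6-methyl-3-(propan-2-yl)phenoxy]-3-[4-methoxy-5-methyl-2-(propan-2-yl)phenoxy]-2-methyl-5-(propan-2-yl)phenol | Cc1c(O)cc(C(C)C)c(Oc2c(C)ccc(C(C)C)c2OCc2ccccc2)c1Oc1cc(C)c(OC)cc1C(C)C | intermediate
23 | 2-(benzyloxy)-3-{4-methoxy-2-[4-methoxy-5-methyl-2-(propan-2-yl)phenoxy]-3-methyl-6-(propan-2-yl)phenoxy}-4-methyl-1-(propan-2-yl)benzene | COc1cc(C(C)C)c(Oc2c(C)ccc(C(C)C)c2OCc2ccccc2)c(Oc2cc(C)c(OC)cc2C(C)C)c1C | intermediate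
24 | 2-{4-methoxy-2-[4-methoxy-5-methyl-2-(propan-2-yl)phenoxy]-3-methyl-6-(propan-2-yl)phenoxy}-3-methyl-6-(propan-2-yl)phenol | COc1cc(C(C)C)c(Oc2c(C)ccc(C(C)C)c2O)c(Oc2cc(C)c(OC)cc2C(C)C)c1C | intermediate
25 | 3-{4-methoxy-2-[4-methoxy-5-methyl-2-(propan-2-yl)phenoxy]-3-methyl-6-(propan-2-yl)phenoxy}-2-methyl-5-(propan-2-yl)cyclohexa-2,5-diene-1,4-dione (CNP0335608.0, achiral) | COc1cc(C(C)C)c(Oc2c(C)c(OC)cc(C(C)C)c2OC2=C(C)C(=O)C=C(C(C)C)C2=O)cc1C | target

**Totals and risks**
Total step count: 14.
Longest linear sequence: 8 steps (1 → 7 → 8 → 10 → 16 → 22 → 23 → 24 → 25; steps 5, 6, 7, 10, 11, 12, 13, 14).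

Steps most likely to fail:

1. Step 11 (Proposed new method). The activated acid may end as the symmetrical anhydride instead of the ketene, the ketene may dimerise or be lost to amine adducts before the [2+2] cycloaddition, the ynol ether may be consumed by addition of unreacted carboxylic acid, or the crowded cyclobutenone may fail to funnel into the 6-pi closure. The fallback sets out from 6 and comes back at 25. It gives up the convergent union and grows rings B and C one after the other on an ynol ether oxygen by Dötz benzannulation, a known reaction in which the larger, here oxygen-bearing, alkyne carbon ends beside the new hydroxyl. Ynol ether 6 and pentacarbonyl[(2E)-1-methoxy-4-methylpent-2-en-1-ylidene]chromium F1 (zerovalent chromium; from (CO)5Cr=C(OCH3)CH3 and 2-methylpropanal by aldol condensation with Et3N and Me3SiCl) in THF at 50 °C, then CO to release the arene, should give 4-methoxy-2-[4-methoxy-5-methyl-2-(propan-2-yl)phenoxy]-3-methyl-6-(propan-2-yl)phenol F2 (the same compound as A3). Treatment as in steps 3 and 4 would give 1-{[(E)-1,2-dichloroethenyl]oxy}-4-methoxy-2-[4-methoxy-5-methyl-2-(propan-2-yl)phenoxy]-3-methyl-6-(propan-2-yl)benzene F3 and then 1-methoxy-3-[4-methoxy-5-methyl-2-(propan-2-yl)phenoxy]-2-methyl-5-(propan-2-yl)-4-(prop-1-yn-1-yloxy)benzene F4. A second benzannulation of F4 with F1 should give 4-methoxy-2-{4-methoxy-2-[4-methoxy-5-methyl-2-(propan-2-yl)phenoxy]-3-methyl-6-(propan-2-yl)phenoxy}-3-methyl-6-(propan-2-yl)phenol F5, which (NH4)2Ce(NO3)6 (tetravalent cerium) in MeCN/H2O at 0 °C would oxidise to quinone 25.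

2. Step 10. Hydroxide may outrun the hindered phenoxide in opening the dichloroepoxide, or the phenoxide may attack the alkene terminus with allylic transposition. The fallback sets out from 13 and 10 and comes back at 16. Carbinol 13 with aqueous NaOH alone (Jocic reaction with hydroxide) would give 2-hydroxy-4-methyl-3-methylidenepentanoic acid F6, which MeI and KHCO3 in DMF would esterify to methyl 2-hydroxy-4-methyl-3-methylidenepentanoate F7. Mitsunobu etherification of F7 with phenol 10 (PPh3, diisopropyl azodicarboxylate, toluene) would give methyl 2-[2-(benzyloxy)-6-methyl-3-(propan-2-yl)phenoxy]-4-methyl-3-methylidenepentanoate F8, and LiOH in THF/H2O would hydrolyse F8 to acid 16.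

3. Step 14. The phenoxyl radical may couple or attack the electron-rich rings A and B instead of capturing O2 at the para carbon, or the oxidation may stall on the hindered phenol. The fallback sets out from 24 and comes back at 25. It brings in the para oxygen by the classical nitrosation–reduction–oxidation sequence of thymoquinone chemistry. NaNO2 and HCl in EtOH at 0 °C should nitrosate only the free phenol, para to OH, to give 2-{4-methoxy-2-[4-methoxy-5-methyl-2-(propan-2-yl)phenoxy]-3-methyl-6-(propan-2-yl)phenoxy}-3-methyl-4-nitroso-6-(propan-2-yl)phenol F9. Na2S2O4 in THF/H2O would reduce F9 to 4-amino-2-{4-methoxy-2-[4-methoxy-5-methyl-2-(propan-2-yl)phenoxy]-3-methyl-6-(propan-2-yl)phenoxy}-3-methyl-6-(propan-2-yl)phenol F10, and FeCl3 (trivalent iron) in aqueous HCl would oxidise F10 to quinone 25 with loss of ammonia.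

**Further compounds**
F1 | step 11 | pentacarbonyl[(2E)-1-methoxy-4-methylpent-2-en-1-ylidene]chromium | COC(/C=C/C(C)C)=[Cr].[C-]#[O+].[C-]#[O+].[C-]#[O+].[C-]#[O+].[C-]#[O+]
F2 | step 11 | 4-methoxy-2-[4-methoxy-5-methyl-2-(propan-2-yl)phenoxy]-3-methyl-6-(propan-2-yl)phenol | COc1cc(C(C)C)c(O)c(Oc2cc(C)c(OC)cc2C(C)C)c1C
F3 | step 11 | 1-{[(E)-1,2-dichloroethenyl]oxy}-4-methoxy-2-[4-methoxy-5-methyl-2-(propan-2-yl)phenoxy]-3-methyl-6-(propan-2-yl)benzene | COc1cc(C(C)C)c(O/C(Cl)=C\Cl)c(Oc2cc(C)c(OC)cc2C(C)C)c1C
F4 | step 11 | 1-methoxy-3-[4-methoxy-5-methyl-2-(propan-2-yl)phenoxy]-2-methyl-5-(propan-2-yl)-4-(prop-1-yn-1-yloxy)benzene | CC#COc1c(C(C)C)cc(OC)c(C)c1Oc1cc(C)c(OC)cc1C(C)C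
F5 | step 11 | 4-methoxy-2-{4-methoxy-2-[4-methoxy-5-methyl-2-(propan-2-yl)phenoxy]-3-methyl-6-(propan-2-yl)phenoxy}-3-methyl-6-(propan-2-yl)phenol | COc1cc(C(C)C)c(O)c(Oc2c(C(C)C)cc(OC)c(C)c2Oc2cc(C)c(OC)cc2C(C)C)c1C
F6 | step 10 | 2-hydroxy-4-methyl-3-methylidenepentanoic acid (racemic) | CC(C)C(=C)C(O)C(O)=O
F7 | step 10 | methyl 2-hydroxy-4-methyl-3-methylidenepentanoate (racemic) | CC(C)C(=C)C(O)C(=O)OC
F8 | step 10 | methyl 2-[2-(benzyloxy)-6-methyl-3-(propan-2-yl)phenoxy]-4-methyl-3-methylidenepentanoate (racemic) | CC(C)C(=C)C(Oc1c(C)ccc(C(C)C)c1OCc1ccccc1)C(=O)OC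
F9 | step 14 | 2-{4-methoxy-2-[4-methoxy-5-methyl-2-(propan-2-yl)phenoxy]-3-methyl-6-(propan-2-yl)phenoxy}-3-methyl-4-nitroso-6-(propan-2-yl)phenol | COc1cc(C(C)C)c(Oc2c(C)c(N=O)cc(C(C)C)c2O)c(Oc2cc(C)c(OC)cc2C(C)C)c1C
F10 | step 14 | 4-amino-2-{4-methoxy-2-[4-methoxy-5-methyl-2-(propan-2-yl)phenoxy]-3-methyl-6-(propan-2-yl)phenoxy}-3-methyl-6-(propan-2-yl)phenol | COc1cc(C(C)C)c(Oc2c(C)c(N)cc(C(C)C)c2O)c(Oc2cc(C)c(OC)cc2C(C)C)c1C
A1 | direct plan | 3-chloro-2-methyl-5-(propan-2-yl)cyclohexa-2,5-diene-1,4-dione | CC1=C(Cl)C(=O)C(C(C)C)=CC1=O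
A2 | direct plan | 3-[4-methoxy-5-methyl-2-(propan-2-yl)phenoxy]-2-methyl-5-(propan-2-yl)cyclohexa-2,5-diene-1,4-dione | COc1cc(C(C)C)c(OC2=C(C)C(=O)C=C(C(C)C)C2=O)cc1C
A3 | direct plan | 4-methoxy-2-[4-methoxy-5-methyl-2-(propan-2-yl)phenoxy]-3-methyl-6-(propan-2-yl)phenol | COc1cc(C(C)C)c(Oc2c(C)c(OC)cc(C(C)C)c2O)cc1C
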